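We have 4 questions on one scheme run in 3 vessels.

    substrate → intermediate (k1 = 0.057 s⁻¹)
    free catalyst + intermediate → free catalyst + target (k2 = 1.8 M⁻¹ s⁻¹)
    free catalyst + target → spent catalyst (k3 = 0.072 M⁻¹ s⁻¹)
    intermediate → decomposed reagent (k4 = 7.8 × 10⁻⁴ s⁻¹)
    substrate + target ⇌ idle adduct, settled at all times (K5 = 4.3 M⁻¹)

| flask | substrate | free catalyst | time | remark |
|---|---|---|---|---|
| winter | 0.19 M (fed, over 6.00 min) | 0.95 mM | 12 min | all but substrate at the start; substrate goes in evenly over 6.00 min, the run ends at 12 min |
| spring | 0.19 M | 0.95 mM |  | a single well-mixed tank run continuously and read at steady state, 12 min in it on average |
| autumn | 0.19 M | 0.95 mM | 12 min | everything together in a closed stirred flask, run for 12 min |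

- in percentages every species weighs as the substrate in it: one idle adduct counts as two
- for target the idle adduct is counted in
- the stated concentrations are those of everything mixed, before any reaction; amounts are the same in each set-up
- the feed brings no volume worth counting
- in an amount of target, one idle adduct counts as one target
- run time (winter): 12 min

- the set-up with the highest amount of intermediate at the outlet or at the end, in percent of the substrate put in ("none" if the first two lie within 2 percentage points) (winter / spring / autumn / none)
- amount of intermediate at the outlet or at the end, in percent of the substrate put in, winter
- amount of intermediate at the outlet or at the end, in percent of the substrate put in, spring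
- amount of intermediate at the outlet or at the end, in percent of the substrate put in, autumn

Substrate has a half-life of 0.203 min by its first step, far shorter than the run, so in autumn we count the charge as intermediate from the start and set the idle adduct aside.

We follow the fraction of intermediate left, not what is made. In autumn its logarithm falls by two sums. One is decomposition, rate constant times time:

D = 0.562

The other, S, is the catalysed constant times free catalyst summed over time, a pseudo-first-order loss. Early on, target made equals S as a fraction of the charge, and the catalyst-spending step then costs free catalyst in proportion to S. Summing that cost to the whole catalyst charge gives

S = √(2 × catalysed constant × catalyst charge / (spending constant × substrate charge)) = 0.500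

We call S the reach of the catalyst charge: our estimate of the logarithmic units of intermediate that charge removes. At the starting rate it takes 4.87 min, shorter than the run, so we take it whole:

autumn: e^(−D−S) = 34.6 %

The second way is a balance. A broken line for autumn, from the full charge through the fraction left once the reach is used to the end value, gives a mean fraction F = 0.547. Spending the catalyst charge against intermediate at F rather than at the full charge puts target at S√F = 37.0 %, decomposed reagent is DF = 30.7 %, and 32.3 % remains as intermediate. The line borrows the first way's endpoint, but both losses are counted separately, and the two ways lie 2.3 percentage points apart.

In winter, portions stay 9.00 min on average, and we assume the same reach: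

winter: 39.8 %

In spring, the fraction of converted substrate left as intermediate is 1/(1+D+X), with X the tank's catalysed term, and 97.6 % of the substrate is converted at the mean hold of 12 min. Two passes from X = S give 0.363, then 0.431:

spring: 49.0 %

Our choice is spring.

The forecast also names spring, with 42 % (39 % to 45 %) for winter, 49.3 % (48 % to 50.5 %) for spring and 33.5 % (31 % to 36 %) for autumn, on the ground that “the catalyst dies in proportion to how much target is around”. Our winter figure is lower by 2.2 points.

The simulation gives spring as best, with 41.7 % in winter, 49.1 % in spring and 33.4 % in autumn. In autumn, the half-life of free catalyst by its spending step falls from 3.4 h at 0.203 min to 2.3 min at 12.0 min. That is shorter than the 15 min half-life of intermediate by decomposition, and 7.23 % of the catalyst charged stands free then. Autumn's result, read backwards, asks for a reach of 0.535 against our 0.500. A neighbouring autumn flask charged with 5.7 × 10⁻⁴ M of free catalyst has a reach of 0.387, which gives 38.7 %, and it ends with 38.7 % intermediate.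

The constants were set for the occasion; what happens was integrated by code.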